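## Retrosynthetic overview

- **Endgame:** The side-chain carbinol is unmasked last by Si–O cleavage. Before that, the enoic acid C=C is disconnected by cross-metathesis into a terminal alkene and acrylic acid.
- **Structural feature used:** In the 5-hydroxy-7-methoxychromone, C4a is flanked by C8a–O1 and C5–OH, two oxygens that are equivalent in a 5-methoxyresorcinol. C4, C3, C2 and the attached CH2–CH(OH) correspond to CO plus a homopropargylic alcohol.
- **Key disconnection:** The pyranone is cut at C4a–C4, C4–C3 and O1–C2 into 2-iodo-5-methoxyresorcinol, CO and (R)-4-silyloxydec-9-en-1-yne. The iodide comes from directed lithiation of the bis-MOM ether. The alkyne comes from (R)-epichlorohydrin by two epoxide openings at CH2 carbons (pentenyl Grignard, then silylacetylide).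
- **Ring order:** The benzene ring is purchased. The pyran-4-one is the only ring built, in the same operation that attaches the chiral chain.

Key step: step 9

Assumption: commercial (R)-epichlorohydrin is taken as enantiopure. No step breaks the C–O bond of its stereocentre, so its enantiopurity carries through to the target, and the descriptor stays R in every intermediate.

## Route

Step 1
Reactants: 1 5-methoxyresorcinol
Product: 2 1-methoxy-3,5-bis(methoxymethoxy)benzene
Conditions: MOMCl (3 equiv), iPr2NEt (4 equiv), CH2Cl2, 0 °C → rt
Reagents that add atoms: chloromethyl methyl ether (MOMCl), COCCl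
Why: O-alkylation of both phenols by the hard electrophile MOMCl (Williamson-type acetal formation) installs the two chelating groups that direct the next step.

Step 2
Reactants: 2 1-methoxy-3,5-bis(methoxymethoxy)benzene
Product: 4 2-iodo-5-methoxy-1,3-bis(methoxymethoxy)benzene, via 2-lithioarene 3 (not isolated)
Conditions: n-BuLi (1.1 equiv), THF, 0 °C; then I2, THF, −78 °C → rt; aq. Na2S2O3 wash
Reagents that add atoms: iodine, II
Why: In this directed ortho-metalation the C–H flanked by two OMOM groups is the best coordinated and most acidic site (OMOM outranks OMe as a director), and the aryllithium is trapped by iodine.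

Step 3
Reactants: 4 2-iodo-5-methoxy-1,3-bis(methoxymethoxy)benzene
Product: 5 2-iodo-5-methoxybenzene-1,3-diol
Conditions: p-TsOH·H2O (20 mol %), MeOH, 40 °C, dark
Reagents that add atoms: none
Why: Acid-catalysed transacetalisation passes both MOM groups to methanol, and a catalytic sulfonic acid without a nucleophilic halide counter-ion should keep ipso-protonation and iodine transfer on the electron-rich ring slow.

Step 4
Reactants: 6 5-bromopent-1-ene; 7 (R)-epichlorohydrin
Product: 9 (R)-1-chlorooct-7-en-2-ol, via pent-4-enylmagnesium bromide 8 (not isolated)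
Conditions: 6, Mg, THF, rt → 40 °C; then 7, CuI (10 mol %), THF, −40 → −20 °C; sat. aq. NH4Cl
Reagents that add atoms: none
Why: The copper-catalysed Grignard opening of a terminal epoxide proceeds by SN2 attack at the unsubstituted ring CH2, faster than chloride displacement, so the stereocentre keeps its C–O bond and its configuration.

Step 5
Reactants: 9 (R)-1-chlorooct-7-en-2-ol
Product: 10 (R)-2-(hex-5-en-1-yl)oxirane
Conditions: NaOH (powder), Et2O, rt
Reagents that add atoms: none
Why: In this intramolecular Williamson closure (3-exo-tet) the alkoxide displaces chloride at the achiral CH2Cl carbon, so the carbinol configuration is retained in the new terminal epoxide.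

Step 6
Reactants: 11 ethynyltrimethylsilane; 10 (R)-2-(hex-5-en-1-yl)oxirane
Product: 13 (R)-1-(trimethylsilyl)dec-9-en-1-yn-4-ol, via lithium trimethylsilylacetylide 12 (not isolated)
Conditions: 11, n-BuLi, THF, −78 °C; BF3·OEt2, then 10, −78 °C; H2O
Reagents that add atoms: none
Why: In the Yamaguchi–Hirao alkynylation the BF3-activated epoxide is opened by the acetylide at its terminal CH2, which again leaves the stereogenic C–O bond untouched.

Step 7
Reactants: 13 (R)-1-(trimethylsilyl)dec-9-en-1-yn-4-ol
Product: 14 (R)-4-(tert-butyldimethylsilyloxy)-1-(trimethylsilyl)dec-9-en-1-yne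
Conditions: TBSCl, imidazole, DMF, rt
Reagents that add atoms: tert-butyldimethylsilyl chloride (TBSCl), CC(C)(C)[Si](C)(C)Cl
Why: Imidazole-promoted O-silylation of an unhindered secondary alcohol gives an ether that is stable to amine, Pd and Ru.

Step 8
Reactants: 14 (R)-4-(tert-butyldimethylsilyloxy)-1-(trimethylsilyl)dec-9-en-1-yne
Product: 15 (R)-4-(tert-butyldimethylsilyloxy)dec-9-en-1-yne
Conditions: K2CO3 (20 mol %), MeOH, rt
Reagents that add atoms: none
Why: Base-catalysed methanolysis (protodesilylation) cleaves the alkynyl C–SiMe3 bond, while the bulky alkyl TBS ether is inert under these conditions.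

Step 9
Reactants: 5 2-iodo-5-methoxybenzene-1,3-diol; 15 (R)-4-(tert-butyldimethylsilyloxy)dec-9-en-1-yne; 16 carbon monoxide
Product: 19 (R)-2-[2-(tert-butyldimethylsilyloxy)oct-7-en-1-yl]-5-hydroxy-7-methoxy-4H-chromen-4-one, via dihydroxyaryl ynone 17 (not isolated), via diethylamino enone 18 (not isolated)
Conditions: 5 (1.2 equiv), PdCl2(dppf)·CH2Cl2 (5 mol %), CO (20 bar), Et2NH (solvent), 90 °C, autoclave, no copper
Reagents that add atoms: none
Why: Pd(0) adds into the C–I bond of 5, CO inserts to give the aroyl-palladium iodide, the amine-deprotonated alkyne 15 is transferred, and reductive elimination releases ynone 17 (new bonds C4a–C4 and C4–C3); this is the known carbonylative Sonogashira coupling–cyclisation of 2-iodophenols with terminal alkynes in a secondary amine. Diethylamine then adds in conjugate fashion to 17 to give amino enone 18, and a flanking phenol oxygen attacks the amine-bearing carbon and expels Et2NH (addition–elimination, overall a 6-endo closure forming O1–C2), which closes the pyran-4-one. Three selectivities are needed: CO insertion ahead of direct alkynylation is favoured by CO pressure, by the absence of copper and by fast migration of the electron-rich, doubly ortho-substituted aryl group; alkyne rather than amine capture of the aroyl-palladium is helped by the two ortho oxygens that shield the acyl carbon from the bulkier amine; and six- rather than five-membered (aurone) closure follows because the amino enone offers only its β-carbon as electrophile. Which hydroxyl cyclises is not an issue, because the two OH groups of 5 are interchanged by the axis through C2 and C5, so either one gives the same chromone, the other ends as the chelated 5-OH, and the methoxy group lands on C7. No stereocentre is formed; the silyloxy carbon has no acidic hydrogen and its C–O bond is not involved, and the TBS group keeps the carbinol from intercepting the aroyl-palladium as an ester.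

Step 10
Reactants: 19 (R)-2-[2-(tert-butyldimethylsilyloxy)oct-7-en-1-yl]-5-hydroxy-7-methoxy-4H-chromen-4-one; 20 acrylic acid
Product: 21 (2E,8R)-8-(tert-butyldimethylsilyloxy)-9-(5-hydroxy-7-methoxy-4-oxo-4H-chromen-2-yl)non-2-enoic acid
Conditions: 20 (3 equiv), Hoveyda–Grubbs II (5 mol %), CH2Cl2, 40 °C
Reagents that add atoms: none
Why: Olefin cross-metathesis of a rapidly reacting terminal alkene with the slowly homodimerising acrylic acid should be selective and give the E geometry under thermodynamic control, while the trisubstituted, electron-poor chromone C2=C3 bond is inert to the carbene.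

Step 11
Reactants: 21 (2E,8R)-8-(tert-butyldimethylsilyloxy)-9-(5-hydroxy-7-methoxy-4-oxo-4H-chromen-2-yl)non-2-enoic acid
Product: 22 penithochromone T, (2E,8R)-8-hydroxy-9-(5-hydroxy-7-methoxy-4-oxo-4H-chromen-2-yl)non-2-enoic acid
Conditions: HF·pyridine, pyridine, THF, 0 °C → rt (PTFE vessel)
Reagents that add atoms: none
Why: Fluoride-driven Si–O cleavage in a buffered, weakly acidic medium frees the carbinol with retention and avoids the basic conditions under which the vinylogously acidic C2–CH2 could lose the β-oxygen by E1cB.

## Compound list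

1 | 5-methoxyresorcinol | COc1cc(O)cc(O)c1 | starting material
2 | 1-methoxy-3,5-bis(methoxymethoxy)benzene | COCOc1cc(OC)cc(OCOC)c1 | intermediate
3 | [4-methoxy-2,6-bis(methoxymethoxy)phenyl]lithium | [Li]c1c(OCOC)cc(OC)cc1OCOC | intermediate
4 | 2-iodo-5-methoxy-1,3-bis(methoxymethoxy)benzene | COCOc1cc(OC)cc(OCOC)c1I | intermediate
5 | 2-iodo-5-methoxybenzene-1,3-diol | COc1cc(O)c(I)c(O)c1 | intermediate
6 | 5-bromopent-1-ene | C=CCCCBr | starting material
7 | (R)-epichlorohydrin | ClC[C@H]1CO1 | starting material
8 | pent-4-enylmagnesium bromide | C=CCCC[Mg]Br | intermediate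
9 | (R)-1-chlorooct-7-en-2-ol | ClC[C@H](O)CCCCC=C | intermediate
10 | (R)-2-(hex-5-en-1-yl)oxirane | C=CCCCC[C@@H]1CO1 | intermediate
11 | ethynyltrimethylsilane | C#C[Si](C)(C)C | starting material
12 | lithium (trimethylsilyl)acetylide | [Li]C#C[Si](C)(C)C | intermediate
13 | (R)-1-(trimethylsilyl)dec-9-en-1-yn-4-ol | C[Si](C)(C)C#CC[C@H](O)CCCCC=C | intermediate
14 | (R)-4-(tert-butyldimethylsilyloxy)-1-(trimethylsilyl)dec-9-en-1-yne | C[Si](C)(C)C#CC[C@H](O[Si](C)(C)C(C)(C)C)CCCCC=C | intermediate
15 | (R)-4-(tert-butyldimethylsilyloxy)dec-9-en-1-yne | C#CC[C@H](O[Si](C)(C)C(C)(C)C)CCCCC=C | intermediate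
16 | carbon monoxide | [C-]#[O+] | starting material
17 | (R)-5-(tert-butyldimethylsilyloxy)-1-(2,6-dihydroxy-4-methoxyphenyl)undec-10-en-2-yn-1-one | COc1cc(O)c(C(=O)C#CC[C@H](O[Si](C)(C)C(C)(C)C)CCCCC=C)c(O)c1 | intermediate
18 | (R,E)-5-(tert-butyldimethylsilyloxy)-3-(diethylamino)-1-(2,6-dihydroxy-4-methoxyphenyl)undeca-2,10-dien-1-one | COc1cc(O)c(C(=O)/C=C(/N(CC)CC)C[C@H](O[Si](C)(C)C(C)(C)C)CCCCC=C)c(O)c1 | intermediate
19 | (R)-2-[2-(tert-butyldimethylsilyloxy)oct-7-en-1-yl]-5-hydroxy-7-methoxy-4H-chromen-4-one | COc1cc(O)c2c(=O)cc(C[C@H](O[Si](C)(C)C(C)(C)C)CCCCC=C)oc2c1 | intermediate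
20 | acrylic acid | C=CC(=O)O | starting material
21 | (2E,8R)-8-(tert-butyldimethylsilyloxy)-9-(5-hydroxy-7-methoxy-4-oxo-4H-chromen-2-yl)non-2-enoic acid | COc1cc(O)c2c(=O)cc(C[C@H](O[Si](C)(C)C(C)(C)C)CCCC/C=C/C(=O)O)oc2c1 | intermediate
22 | penithochromone T | COc1cc(O)c2c(=O)cc(C[C@H](O)CCCC/C=C/C(=O)O)oc2c1 | target

## Step count

Total step count: 11
Longest linear sequence: 8 steps (steps 4–11, from 6 and 7)

## Steps most likely to fail

**1. Step 9.**
- **Risk:**
  - CO insertion may lose out to direct alkynylation or to reduction of the C–I bond of the hindered, electron-rich iodide.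
  - The aroyl-palladium may be captured by diethylamine.
  - Long heating in amine may trigger β-elimination of the silyloxy group next to the vinylogously acidic C2–CH2.
- **Fallback:** An organolithium route to the ynone, without palladium or CO. It sets out from 2 and 15 and rejoins the route at 22.
  - Aryllithium 3, made from 2 as in step 2, is quenched with DMF to give 4-methoxy-2,6-bis(methoxymethoxy)benzaldehyde F1.
  - Alkyne 15 is deprotonated with n-BuLi (THF, −78 °C) and added to F1 to give the propargylic alcohol F2. Both epimers form at the new carbinol, which is oxidised in the next operation.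
  - MnO2 in CH2Cl2 gives the bis-MOM ynone F3.
  - Et2NH in EtOH at rt adds to give the bis-MOM diethylamino enone F4.
  - HCl in MeOH at 50 °C removes both MOM groups and the silyl ether and closes the pyranone with loss of the amine. This gives (R)-5-hydroxy-2-(2-hydroxyoct-7-en-1-yl)-7-methoxy-4H-chromen-4-one F5.
  - Cross-metathesis of F5 with 20 under the conditions of step 10 leads directly to 22.

**2. Step 3.**
- **Risk:** Ipso-protonation of the iodine-bearing carbon, which is activated by three oxygen substituents, may cause loss or migration of iodine during the acidic acetal cleavage.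
- **Fallback:** Protecting-group-free iodination. It sets out from 1 and rejoins the route at 5.
  - Compound 1 is iodinated directly with I2 and NaHCO3 in H2O–THF at 0 °C. This is the known bicarbonate iodination of resorcinols, which favours the position between the two hydroxyls.
  - Compound 5 is separated from any regioisomer by crystallisation or chromatography.
  - No acid is involved, and the fallback makes no compound outside the list (F0).

**3. Step 10.**
- **Risk:**
  - The chelating 5-hydroxy-4-oxo unit or the free acid may bind the catalyst and slow turnover.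
  - The terminal alkene may homodimerise.
  - Ruthenium hydrides may cause chain-walking of the alkene.
- **Fallback:** Oxidative cleavage followed by olefination. It sets out from 19 and rejoins the route at 22.
  - Lemieux–Johnson cleavage (cat. OsO4, NaIO4, 2,6-lutidine, dioxane–H2O) gives (R)-6-(tert-butyldimethylsilyloxy)-7-(5-hydroxy-7-methoxy-4-oxo-4H-chromen-2-yl)heptanal F6.
  - Wittig reaction with the stabilised ylide tert-butyl (triphenylphosphoranylidene)acetate in CH2Cl2 at rt gives the E-configured tert-butyl enoate F7.
  - TFA–CH2Cl2–H2O at 0 °C → rt removes the tert-butyl ester and the silyl ether together to give 22.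

## Further compounds

F1 | step 9 | 4-methoxy-2,6-bis(methoxymethoxy)benzaldehyde | COCOc1cc(OC)cc(OCOC)c1C=O
F2 | step 9 | (5R)-5-(tert-butyldimethylsilyloxy)-1-[4-methoxy-2,6-bis(methoxymethoxy)phenyl]undec-10-en-2-yn-1-ol (both C1 epimers) | COCOc1cc(OC)cc(OCOC)c1C(O)C#CC[C@H](O[Si](C)(C)C(C)(C)C)CCCCC=C
F3 | step 9 | (R)-5-(tert-butyldimethylsilyloxy)-1-[4-methoxy-2,6-bis(methoxymethoxy)phenyl]undec-10-en-2-yn-1-one | COCOc1cc(OC)cc(OCOC)c1C(=O)C#CC[C@H](O[Si](C)(C)C(C)(C)C)CCCCC=C
F4 | step 9 | (R,E)-5-(tert-butyldimethylsilyloxy)-3-(diethylamino)-1-[4-methoxy-2,6-bis(methoxymethoxy)phenyl]undeca-2,10-dien-1-one | COCOc1cc(OC)cc(OCOC)c1C(=O)/C=C(/N(CC)CC)C[C@H](O[Si](C)(C)C(C)(C)C)CCCCC=C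
F5 | step 9 | (R)-5-hydroxy-2-(2-hydroxyoct-7-en-1-yl)-7-methoxy-4H-chromen-4-one | COc1cc(O)c2c(=O)cc(C[C@H](O)CCCCC=C)oc2c1
F0 | step 3 | none | none
F6 | step 10 | (R)-6-(tert-butyldimethylsilyloxy)-7-(5-hydroxy-7-methoxy-4-oxo-4H-chromen-2-yl)heptanal | COc1cc(O)c2c(=O)cc(C[C@H](O[Si](C)(C)C(C)(C)C)CCCCC=O)oc2c1
F7 | step 10 | tert-butyl (2E,8R)-8-(tert-butyldimethylsilyloxy)-9-(5-hydroxy-7-methoxy-4-oxo-4H-chromen-2-yl)non-2-enoate | COc1cc(O)c2c(=O)cc(C[C@H](O[Si](C)(C)C(C)(C)C)CCCC/C=C/C(=O)OC(C)(C)C)oc2c1
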